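(The readings were generated by integration with made-up constants, and the scatter is random.)

What do 1% more coupling partner and 1% more free catalyst do to the rate of making left-handed product at the moment 5.0% of both substrates together is converted?

| setting | elm | birch | flask |
|---|---|---|---|
| left-handed substrate | 0.050 M | 0.050 M | 0.050 M |
| right-handed substrate | 0.050 M | 0.050 M | 0.050 M |
| coupling partner | 1.2 equiv | 0.60 equiv | 1.20 equiv |
| free catalyst | 0.53 mol% | 0.53 mol% | 0.53 mol% |
| impurity | 43 µM | 43 µM | 43 µM |
| remark | the very flask that is asked about, followed so far | run made earlier |  |

| run | time / min | left-handed product / % | left-handed substrate / % |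
|---|---|---|---|
| elm | 1.33 | 2.4 | 47.9 |
| elm | 2.50 | 3.5 | 46.7 |
| elm | 4.00 | 5.9 | 45.2 |
| elm | 8.00 | 9.9 | 41.7 |
| elm | 15.0 | 16.1 | 37.3 |
| birch | 3.00 | 2.3 | 48.3 |
| birch | 5.00 | 3.4 | 46.9 |
| birch | 10.0 | 6.3 | 45.0 |
| birch | 20.0 | 10.6 | 42.4 |
| birch | 40.0 | 17.0 | 39.2 |

(each reading ± 0.3 percentage points)

* apparent order in coupling partner when 5.0% of the left-handed substrate and right-handed substrate together are converted (percent change of the rate of making left-handed product for one percent more coupling partner charged)
* apparent order in free catalyst when 5.0% of the left-handed substrate and right-handed substrate together are converted (percent change of the rate of making left-handed product for one percent more free catalyst charged)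

- free catalyst is single-handed; left-handed substrate and right-handed substrate are mirror images of each other, charged as a racemate, each of them at the stated concentration
- the numbers in the tables scatter with a standard deviation of 0.3 percentage points
- steps thought possible: coupling partner + free catalyst + right-handed substrate -> free catalyst + right-handed product; coupling partner + free catalyst + left-handed substrate -> free catalyst + left-handed product; left-handed substrate <-> right-handed substrate; free catalyst + impurity -> spent catalyst
- no earlier run changes the charge of free catalyst; that part of a forecast is a guess

Elm has 3.5% of left-handed product at 2.50 min, while birch, with half the coupling partner, has 3.4% at 5.00 min. We therefore start from a rate of order one in coupling partner, and we assume the same for free catalyst. But we look at a fixed conversion, so a bigger charge loses the same amount by then, and what remains grows by a larger percentage.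

Take the coupling partner first. Its charge is 0.0600 M, and the look takes 0.00500 M from it:

order in coupling partner = charge / (charge − used) = 1.09

This look ratio, the charge over what remains at the look, is our estimate of the apparent order.

Now take the free catalyst. Its charge is 265 µM. We assume that by the look, which elm reaches between 2.50 min and 4.00 min, the impurity, a catalyst poison in the usual term, has taken its 43 µM:

order in free catalyst = charge / (charge − lost) = 1.19

The forecast gives 1.06 and 1.05, reasoning from “43 µM against 530 µM catalyst”. Our catalyst charge differs from that, and our orders, 1.09 and 1.19, are both higher than the forecast's.

    coupling partner + free catalyst + right-handed substrate → free catalyst + right-handed product (k = 1.30 /M²/s)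
    coupling partner + free catalyst + left-handed substrate → free catalyst + left-handed product (k = 37.0 /M²/s)
    left-handed substrate ⇌ right-handed substrate (k = 7.10 × 10⁻⁴ /s)
    free catalyst + impurity → spent catalyst (k = 200 /M/s)

The flask gives 1.1 and 1.2, both within the forecast's tolerance. The first stands close to our look ratio of 1.09. At 5.00 min the flask holds impurity at 0% of its charge, with spent catalyst at 16.2% and free catalyst at 83.8% of the catalyst charged, so the charge over the free catalyst then is 1.19. Birch has half the coupling partner of the flask, so the same conversion takes twice the share of its charge, and the look ratio 1.09 becomes 1.20.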